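**Retrosynthetic overview**

1. Schizotenuin A ← nona-allyl derivative 24 (palladium-catalysed deallylation last) ← diacid 20 + two molecules of allyl-protected (R)-danshensu 22; both ester links are made in one double acylation and both stereocenters are bought with danshensu.
2. 20 ← benzofuran 13: the C5 acrylic acid from the C5 ester (reduction, oxidation, Doebner), the C7 allyl ether from the C7 acetate (cleaved in the same reduction, then allylated), the C3 acid from its tert-butyl ester.
3. Structural feature: on the benzo ring the oxygen sits at C7, beside the ring-fusion carbon C7a that carries the furan oxygen O1, and the only carbon substituent sits at C5, meta to it. This pattern arises when the CH2CO2H arm of a furan-3-ylmethylene succinate acylates the free furan α-carbon (bond C7–C7a).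
4. 13 ← Stobbe half-ester 10 ← 4-formylfuran 8 + diethyl succinate; 8 ← chloromethylfuran 7 (Kornblum) ← β-keto ester 4 + 1,3-dichloroacetone (Feist–Benary) ← benzoate 2 + tert-butyl acetate (Claisen).
5. Ring order: the three catechol rings are bought; the furan ring is made first (step 3) and the benzo ring is annulated onto it second (step 6).

Key step: step 6

Remark on the chemistry: all seven phenols and both lactate carboxyls are carried as allyl ethers/esters rather than methyl ethers, because neutral palladium-catalysed deallylation spares the two ester links, the (E)-alkene and the α-acyloxy stereocenters; (R)-danshensu is taken as the commercial free acid.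

**Route**

Step 1
Reactants: 1 methyl 3,4-dihydroxybenzoate
Product: 2 methyl 3,4-bis(allyloxy)benzoate
Conditions: allyl bromide, K2CO3, DMF, 60 °C
Reagents that add atoms: allyl bromide, C=CCBr
Why: Williamson O-alkylation of both phenoxides by allyl bromide under carbonate base; the methyl ester is untouched.

Step 2
Reactants: 2 methyl 3,4-bis(allyloxy)benzoate; 3 tert-butyl acetate
Product: 4 tert-butyl 3-[3,4-bis(allyloxy)phenyl]-3-oxopropanoate
Conditions: 3, LiN(i-Pr)2 (2.3 equiv each), THF, −78 °C; then 2, −78 to 0 °C; aq. NH4Cl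
Reagents that add atoms: none
Why: Crossed Claisen condensation in which the non-enolisable benzoate is acylated by pre-formed LiCH2CO2t-Bu, the second equivalent of enolate deprotonating the β-keto ester and driving the equilibrium.

Step 3
Reactants: 4 tert-butyl 3-[3,4-bis(allyloxy)phenyl]-3-oxopropanoate; 5 1,3-dichloroacetone
Product: 7 tert-butyl 2-[3,4-bis(allyloxy)phenyl]-4-(chloromethyl)furan-3-carboxylate, via hydroxydihydrofuran 6 (not isolated)
Conditions: i-Pr2NEt, THF, 0 °C to rt; then PPTS (cat.), toluene, 70 °C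
Reagents that add atoms: none
Why: Feist–Benary furan synthesis in which the enolate carbon of 4 adds to the strongly electrophilic ketone of 5 (aldol), the aryl-ketone enol oxygen displaces one chloride (5-exo-tet) to give 6, and mild acid dehydration aromatises it, leaving the second CH2Cl at C4 and C5 unsubstituted.

Step 4
Reactants: 7 tert-butyl 2-[3,4-bis(allyloxy)phenyl]-4-(chloromethyl)furan-3-carboxylate
Product: 8 tert-butyl 2-[3,4-bis(allyloxy)phenyl]-4-formylfuran-3-carboxylate
Conditions: DMSO, NaHCO3, NaI (cat.), 70 °C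
Reagents that add atoms: dimethyl sulfoxide, CS(C)=O
Why: Kornblum oxidation in which iodide-assisted SN2 displacement of the furylmethyl chloride by the sulfoxide oxygen gives an alkoxysulfonium salt that NaHCO3 collapses to the aldehyde with loss of dimethyl sulfide, the moderate temperature limiting lactonisation onto the neighbouring tert-butyl ester.

Step 5
Reactants: 8 tert-butyl 2-[3,4-bis(allyloxy)phenyl]-4-formylfuran-3-carboxylate; 9 diethyl succinate
Product: 10 (E)-4-{5-[3,4-bis(allyloxy)phenyl]-4-(tert-butoxycarbonyl)furan-3-yl}-3-(ethoxycarbonyl)but-3-enoic acid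
Conditions: KOt-Bu, t-BuOH/THF, rt to 45 °C; then 1 M HCl, 0 °C
Reagents that add atoms: none
Why: Stobbe condensation (aldol addition, lactonisation to the paraconic ester, E1cB ring opening) should give the half-ester with the (E)-alkene, furyl cis to CH2CO2H, while the bulky and poorly electrophilic tert-butyl ester cannot trap the aldolate as a fused lactone.

Step 6
Reactants: 10 (E)-4-{5-[3,4-bis(allyloxy)phenyl]-4-(tert-butoxycarbonyl)furan-3-yl}-3-(ethoxycarbonyl)but-3-enoic acid
Product: 13 3-tert-butyl 5-ethyl 7-acetoxy-2-[3,4-bis(allyloxy)phenyl]benzofuran-3,5-dicarboxylate, via mixed anhydride 11 (not isolated), via 7-hydroxybenzofuran 12 (not isolated)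
Conditions: Ac2O, NaOAc, 110 °C
Reagents that add atoms: acetic anhydride, CC(=O)OC(C)=O
Why: Acetic anhydride converts the CH2CO2H arm into mixed anhydride 11, which (directly or through the derived dienylketene) acylates the only unsubstituted furan α-carbon and forms C7–C7a; the σ-complex is stabilised by the ring oxygen and by the conjugated 3,4-bis(allyloxy)phenyl group at the other α-carbon. The resulting ring ketone tautomerises to the aromatic phenol 12, which is acetylated in the same pot. The closest known reaction type is the Stobbe half-ester cyclisation with acetic anhydride and sodium acetate, which turns arylmethylene succinates into acetoxynaphthoates and acetoxybenzofuran carboxylates. The benzo ring closes by a six-membered Friedel–Crafts acylation, 6-exo-trig at the acyl carbon (equivalently a 6π-electrocyclisation of the ketene), and no stereocenter is formed. The step needs regioselectivity, and it is secured because the other furan carbon flanking the side chain carries the tert-butyl ester and because the (E)-alkene holds the acyl arm cis to the furan. The buffered, Lewis-acid-free medium should spare the tert-butyl ester, and the aryl allyl ethers lie well below the temperature of Claisen rearrangement.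

Step 7
Reactants: 13 3-tert-butyl 5-ethyl 7-acetoxy-2-[3,4-bis(allyloxy)phenyl]benzofuran-3,5-dicarboxylate
Product: 14 tert-butyl 2-[3,4-bis(allyloxy)phenyl]-7-hydroxy-5-(hydroxymethyl)benzofuran-3-carboxylate
Conditions: i-Bu2AlH (4.5 equiv), CH2Cl2, −78 °C; aq. potassium sodium tartrate
Reagents that add atoms: none
Why: Hydride reduction with i-Bu2AlH at low temperature takes the unhindered benzoate-type ethyl ester to the benzylic alcohol and in the same operation cleaves the reactive aryl acetate reductively to the aluminium phenoxide, whereas the C3 tert-butyl ester is shielded by the C2 aryl group and deactivated as a vinylogous carbonate; allyl ethers are inert.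

Step 8
Reactants: 14 tert-butyl 2-[3,4-bis(allyloxy)phenyl]-7-hydroxy-5-(hydroxymethyl)benzofuran-3-carboxylate
Product: 15 tert-butyl 7-(allyloxy)-2-[3,4-bis(allyloxy)phenyl]-5-(hydroxymethyl)benzofuran-3-carboxylate
Conditions: allyl bromide (1.1 equiv), K2CO3, DMF, rt to 40 °C
Reagents that add atoms: allyl bromide, C=CCBr
Why: Chemoselective Williamson allylation, since carbonate deprotonates only the phenol and not the benzylic alcohol, so the third aryl allyl ether is installed while the primary alcohol stays free.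

Step 9
Reactants: 15 tert-butyl 7-(allyloxy)-2-[3,4-bis(allyloxy)phenyl]-5-(hydroxymethyl)benzofuran-3-carboxylate
Product: 16 tert-butyl 7-(allyloxy)-2-[3,4-bis(allyloxy)phenyl]-5-formylbenzofuran-3-carboxylate
Conditions: MnO2, CH2Cl2, rt
Reagents that add atoms: none
Why: MnO2 oxidises the benzylic alcohol selectively to the aldehyde without touching allyl ethers or esters.

Step 10
Reactants: 16 tert-butyl 7-(allyloxy)-2-[3,4-bis(allyloxy)phenyl]-5-formylbenzofuran-3-carboxylate; 17 malonic acid
Product: 19 (E)-3-{7-(allyloxy)-2-[3,4-bis(allyloxy)phenyl]-3-(tert-butoxycarbonyl)benzofuran-5-yl}acrylic acid, via arylidenemalonic acid 18 (not isolated)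
Conditions: pyridine, piperidine (cat.), 90 °C
Reagents that add atoms: none
Why: Knoevenagel–Doebner condensation, piperidine-catalysed condensation with malonic acid followed by decarboxylation in pyridine, should give the (E)-acrylic acid as the thermodynamic isomer.

Step 11
Reactants: 19 (E)-3-{7-(allyloxy)-2-[3,4-bis(allyloxy)phenyl]-3-(tert-butoxycarbonyl)benzofuran-5-yl}acrylic acid
Product: 20 7-(allyloxy)-2-[3,4-bis(allyloxy)phenyl]-5-[(E)-2-carboxyvinyl]benzofuran-3-carboxylic acid
Conditions: TFA, CH2Cl2, 0 °C to rt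
Reagents that add atoms: none
Why: Acidolysis of the tert-butyl ester with loss of isobutene leaves the allyl ethers, the acrylic acid and the benzofuran untouched.

Step 12
Reactants: 21 (R)-3-(3,4-dihydroxyphenyl)-2-hydroxypropanoic acid (danshensu)
Product: 22 allyl (R)-3-[3,4-bis(allyloxy)phenyl]-2-hydroxypropanoate
Conditions: allyl bromide (3.3 equiv), K2CO3, DMF, rt, Ar
Reagents that add atoms: allyl bromide, C=CCBr
Why: Carbonate deprotonates only the carboxylic acid and the two phenols, so Williamson-type alkylation takes place at these three oxygens and leaves the secondary alcohol free; the stereocenter is not involved and stays (R).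

Step 13
Reactants: 20 7-(allyloxy)-2-[3,4-bis(allyloxy)phenyl]-5-[(E)-2-carboxyvinyl]benzofuran-3-carboxylic acid; 22 allyl (R)-3-[3,4-bis(allyloxy)phenyl]-2-hydroxypropanoate (2.4 equiv)
Product: 24 nona-O-allyl schizotenuin A (all seven phenols as allyl ethers; both lactate carboxyls as allyl esters; both centers R), via bis(acid chloride) 23 (not isolated)
Conditions: (COCl)2, DMF (cat.), CH2Cl2, 0 °C to rt; concentrate; then 22, pyridine, DMAP (cat.), CH2Cl2, 0 °C to rt
Reagents that add atoms: oxalyl chloride, O=C(Cl)C(=O)Cl (chlorine only in the intermediate 23)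
Why: Both acids are converted to acid chlorides and DMAP-catalysed acylation of the secondary alcohol of 22 forms both esters at once; the C–O bond at the lactate stereocenter is not broken and no ketene pathway exists for these acyl chlorides, so both centers remain (R).

Step 14
Reactants: 24 nona-O-allyl schizotenuin A
Product: 25 schizotenuin A
Conditions: Pd(PPh3)4 (cat.), morpholine, THF, rt, Ar; then aq. HCl to pH 2
Reagents that add atoms: none
Why: Tsuji–Trost deallylation in which zerovalent palladium ionises the seven aryl allyl ethers and two allyl esters to π-allyl complexes that morpholine intercepts, freeing all phenols and both acids under conditions that spare the (E)-alkene, the two ester links and the two (R)-stereocenters.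

**Compound list**

1 | methyl 3,4-dihydroxybenzoate | COC(=O)c1ccc(O)c(O)c1 | starting material
2 | methyl 3,4-bis(allyloxy)benzoate | COC(=O)c1ccc(OCC=C)c(OCC=C)c1 | intermediate
3 | tert-butyl acetate | CC(=O)OC(C)(C)C | starting material
4 | tert-butyl 3-[3,4-bis(allyloxy)phenyl]-3-oxopropanoate | C=CCOc1ccc(C(=O)CC(=O)OC(C)(C)C)cc1OCC=C | intermediate
5 | 1,3-dichloroacetone | ClCC(=O)CCl | starting material
6 | tert-butyl 2-[3,4-bis(allyloxy)phenyl]-4-(chloromethyl)-4-hydroxy-4,5-dihydrofuran-3-carboxylate (racemic, not isolated) | C=CCOc1ccc(C2=C(C(=O)OC(C)(C)C)C(O)(CCl)CO2)cc1OCC=C | intermediate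
7 | tert-butyl 2-[3,4-bis(allyloxy)phenyl]-4-(chloromethyl)furan-3-carboxylate | C=CCOc1ccc(-c2occ(CCl)c2C(=O)OC(C)(C)C)cc1OCC=C | intermediate
8 | tert-butyl 2-[3,4-bis(allyloxy)phenyl]-4-formylfuran-3-carboxylate | C=CCOc1ccc(-c2occ(C=O)c2C(=O)OC(C)(C)C)cc1OCC=C | intermediate
9 | diethyl succinate | CCOC(=O)CCC(=O)OCC | starting material
10 | (E)-4-{5-[3,4-bis(allyloxy)phenyl]-4-(tert-butoxycarbonyl)furan-3-yl}-3-(ethoxycarbonyl)but-3-enoic acid | OC(=O)C/C(C(=O)OCC)=C\c1coc(-c2ccc(OCC=C)c(OCC=C)c2)c1C(=O)OC(C)(C)C | intermediate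
11 | acetic (E)-4-{5-[3,4-bis(allyloxy)phenyl]-4-(tert-butoxycarbonyl)furan-3-yl}-3-(ethoxycarbonyl)but-3-enoic anhydride (not isolated) | CC(=O)OC(=O)C/C(C(=O)OCC)=C\c1coc(-c2ccc(OCC=C)c(OCC=C)c2)c1C(=O)OC(C)(C)C | intermediate
12 | 3-tert-butyl 5-ethyl 2-[3,4-bis(allyloxy)phenyl]-7-hydroxybenzofuran-3,5-dicarboxylate (not isolated) | CCOC(=O)c1cc(O)c2oc(-c3ccc(OCC=C)c(OCC=C)c3)c(C(=O)OC(C)(C)C)c2c1 | intermediate
13 | 3-tert-butyl 5-ethyl 7-acetoxy-2-[3,4-bis(allyloxy)phenyl]benzofuran-3,5-dicarboxylate | CCOC(=O)c1cc(OC(C)=O)c2oc(-c3ccc(OCC=C)c(OCC=C)c3)c(C(=O)OC(C)(C)C)c2c1 | intermediate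
14 | tert-butyl 2-[3,4-bis(allyloxy)phenyl]-7-hydroxy-5-(hydroxymethyl)benzofuran-3-carboxylate | OCc1cc(O)c2oc(-c3ccc(OCC=C)c(OCC=C)c3)c(C(=O)OC(C)(C)C)c2c1 | intermediate
15 | tert-butyl 7-(allyloxy)-2-[3,4-bis(allyloxy)phenyl]-5-(hydroxymethyl)benzofuran-3-carboxylate | OCc1cc(OCC=C)c2oc(-c3ccc(OCC=C)c(OCC=C)c3)c(C(=O)OC(C)(C)C)c2c1 | intermediate
16 | tert-butyl 7-(allyloxy)-2-[3,4-bis(allyloxy)phenyl]-5-formylbenzofuran-3-carboxylate | O=Cc1cc(OCC=C)c2oc(-c3ccc(OCC=C)c(OCC=C)c3)c(C(=O)OC(C)(C)C)c2c1 | intermediate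
17 | malonic acid | OC(=O)CC(=O)O | starting material
18 | 2-({7-(allyloxy)-2-[3,4-bis(allyloxy)phenyl]-3-(tert-butoxycarbonyl)benzofuran-5-yl}methylene)malonic acid (not isolated) | OC(=O)C(C(=O)O)=Cc1cc(OCC=C)c2oc(-c3ccc(OCC=C)c(OCC=C)c3)c(C(=O)OC(C)(C)C)c2c1 | intermediate
19 | (E)-3-{7-(allyloxy)-2-[3,4-bis(allyloxy)phenyl]-3-(tert-butoxycarbonyl)benzofuran-5-yl}acrylic acid | OC(=O)/C=C/c1cc(OCC=C)c2oc(-c3ccc(OCC=C)c(OCC=C)c3)c(C(=O)OC(C)(C)C)c2c1 | intermediate
20 | 7-(allyloxy)-2-[3,4-bis(allyloxy)phenyl]-5-[(E)-2-carboxyvinyl]benzofuran-3-carboxylic acid | OC(=O)/C=C/c1cc(OCC=C)c2oc(-c3ccc(OCC=C)c(OCC=C)c3)c(C(=O)O)c2c1 | intermediate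
21 | (R)-3-(3,4-dihydroxyphenyl)-2-hydroxypropanoic acid (danshensu) | O[C@H](Cc1ccc(O)c(O)c1)C(=O)O | starting material
22 | allyl (R)-3-[3,4-bis(allyloxy)phenyl]-2-hydroxypropanoate | O[C@H](Cc1ccc(OCC=C)c(OCC=C)c1)C(=O)OCC=C | intermediate
23 | 7-(allyloxy)-2-[3,4-bis(allyloxy)phenyl]-5-[(E)-3-chloro-3-oxoprop-1-enyl]benzofuran-3-carbonyl chloride (not isolated) | O=C(Cl)/C=C/c1cc(OCC=C)c2oc(-c3ccc(OCC=C)c(OCC=C)c3)c(C(Cl)=O)c2c1 | intermediate
24 | nona-O-allyl schizotenuin A: (R)-1-(allyloxy)-3-[3,4-bis(allyloxy)phenyl]-1-oxopropan-2-yl 7-(allyloxy)-2-[3,4-bis(allyloxy)phenyl]-5-[(E)-3-{[(R)-1-(allyloxy)-3-[3,4-bis(allyloxy)phenyl]-1-oxopropan-2-yl]oxy}-3-oxoprop-1-enyl]benzofuran-3-carboxylate | O=C(/C=C/c1cc(OCC=C)c2oc(-c3ccc(OCC=C)c(OCC=C)c3)c(C(=O)O[C@H](Cc3ccc(OCC=C)c(OCC=C)c3)C(=O)OCC=C)c2c1)O[C@H](Cc1ccc(OCC=C)c(OCC=C)c1)C(=O)OCC=C | intermediate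
25 | schizotenuin A | O=C(/C=C/c1cc(O)c2oc(-c3ccc(O)c(O)c3)c(C(=O)O[C@H](Cc3ccc(O)c(O)c3)C(=O)O)c2c1)O[C@H](Cc1ccc(O)c(O)c1)C(=O)O | target

**Step count and risks**

Total step count: 14. Longest linear sequence: 13 steps (steps 1–11, 13 and 14; step 12 is the side branch that supplies 22).

Steps most likely to fail:

Step 3. The enolate of 4 may attack a CH2Cl carbon of dichloroacetone instead of its carbonyl (C-alkylation followed by Paal–Knorr-type closure), which would place the chloromethyl group at C5 and destroy the free α-position. The chloromethylfuran may also lactonise onto the tert-butyl ester during dehydration or during the following Kornblum step. The fallback sets out from 4 and returns at 8, replacing steps 3 and 4. A Feist–Benary reaction of 4 with ethyl bromopyruvate (i-Pr2NEt, THF, 0 °C to rt; then PPTS, toluene, 70 °C), whose far more electrophilic keto group enforces aldol-first addition, should give the hydroxydihydrofuran diester F1 and, after dehydration, the furan diester F2. Reduction with i-Bu2AlH (CH2Cl2, −78 °C) should reduce only the unhindered ethyl ester to the hydroxymethylfuran F3, and MnO2 oxidation in CH2Cl2 would then give aldehyde 8.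

Step 6. In hot acetic anhydride the tert-butyl group may be lost by thermal or acetic-acid-promoted elimination, and the electron-rich furan may oligomerise faster than the ring closes. The fallback sets out from 10 and returns at 13. Half-ester 10 is converted under neutral conditions with 1-chloro-N,N,2-trimethylprop-1-enylamine (CH2Cl2, 0 °C) into the acid chloride F4. Treatment with Et3N in toluene (rt to 60 °C) should dehydrochlorinate it to the dienylketene F5, whose 6π-electrocyclisation onto the furan C=C and tautomerisation should give phenol 12 without acid or high temperature. Acetylation of 12 in the same flask (Ac2O, DMAP cat., rt) then gives 13.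

Step 13. Forcing two different acid chlorides at once may give incomplete acylation at the hindered C3 carbonyl, hence mixtures of mono- and bis-esters that are hard to separate, and longer exposure of the lactate ester to base. The fallback sets out from 16 and 22 and returns at 24, replacing steps 10, 11 and 13. Alcohol 22 is esterified with diethylphosphonoacetic acid (DCC, DMAP, CH2Cl2) to the phosphonate F6. A Masamune–Roush Horner–Wadsworth–Emmons olefination of 16 with F6 (LiCl, DBU, MeCN, rt) should give the (E)-acrylate tert-butyl ester F7, which already carries the first lactate. TFA in CH2Cl2 then frees the mono-acid F8, now the only acid in the molecule. It is converted alone into the acid chloride F9 ((COCl)2, cat. DMF, CH2Cl2) and esterified with an excess of 22 (pyridine, DMAP) to give 24.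

**Further compounds**

F1 | step 3 | 3-tert-butyl 4-ethyl 2-[3,4-bis(allyloxy)phenyl]-4-hydroxy-4,5-dihydrofuran-3,4-dicarboxylate (racemic) | CCOC(=O)C1(O)COC(c2ccc(OCC=C)c(OCC=C)c2)=C1C(=O)OC(C)(C)C
F2 | step 3 | 3-tert-butyl 4-ethyl 2-[3,4-bis(allyloxy)phenyl]furan-3,4-dicarboxylate | CCOC(=O)c1coc(-c2ccc(OCC=C)c(OCC=C)c2)c1C(=O)OC(C)(C)C
F3 | step 3 | tert-butyl 2-[3,4-bis(allyloxy)phenyl]-4-(hydroxymethyl)furan-3-carboxylate | OCc1coc(-c2ccc(OCC=C)c(OCC=C)c2)c1C(=O)OC(C)(C)C
F4 | step 6 | tert-butyl 2-[3,4-bis(allyloxy)phenyl]-4-[(E)-4-chloro-2-(ethoxycarbonyl)-4-oxobut-1-enyl]furan-3-carboxylate | O=C(Cl)C/C(C(=O)OCC)=C\c1coc(-c2ccc(OCC=C)c(OCC=C)c2)c1C(=O)OC(C)(C)C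
F5 | step 6 | tert-butyl 2-[3,4-bis(allyloxy)phenyl]-4-[(1E)-2-(ethoxycarbonyl)-4-oxobuta-1,3-dienyl]furan-3-carboxylate (dienylketene) | O=C=C/C(C(=O)OCC)=C\c1coc(-c2ccc(OCC=C)c(OCC=C)c2)c1C(=O)OC(C)(C)C
F6 | step 13 | allyl (R)-3-[3,4-bis(allyloxy)phenyl]-2-{[2-(diethoxyphosphoryl)acetyl]oxy}propanoate | CCOP(=O)(OCC)CC(=O)O[C@H](Cc1ccc(OCC=C)c(OCC=C)c1)C(=O)OCC=C
F7 | step 13 | tert-butyl 7-(allyloxy)-2-[3,4-bis(allyloxy)phenyl]-5-[(E)-3-{[(R)-1-(allyloxy)-3-[3,4-bis(allyloxy)phenyl]-1-oxopropan-2-yl]oxy}-3-oxoprop-1-enyl]benzofuran-3-carboxylate | O=C(/C=C/c1cc(OCC=C)c2oc(-c3ccc(OCC=C)c(OCC=C)c3)c(C(=O)OC(C)(C)C)c2c1)O[C@H](Cc1ccc(OCC=C)c(OCC=C)c1)C(=O)OCC=C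
F8 | step 13 | 7-(allyloxy)-2-[3,4-bis(allyloxy)phenyl]-5-[(E)-3-{[(R)-1-(allyloxy)-3-[3,4-bis(allyloxy)phenyl]-1-oxopropan-2-yl]oxy}-3-oxoprop-1-enyl]benzofuran-3-carboxylic acid | O=C(/C=C/c1cc(OCC=C)c2oc(-c3ccc(OCC=C)c(OCC=C)c3)c(C(=O)O)c2c1)O[C@H](Cc1ccc(OCC=C)c(OCC=C)c1)C(=O)OCC=C
F9 | step 13 | 7-(allyloxy)-2-[3,4-bis(allyloxy)phenyl]-5-[(E)-3-{[(R)-1-(allyloxy)-3-[3,4-bis(allyloxy)phenyl]-1-oxopropan-2-yl]oxy}-3-oxoprop-1-enyl]benzofuran-3-carbonyl chloride | O=C(/C=C/c1cc(OCC=C)c2oc(-c3ccc(OCC=C)c(OCC=C)c3)c(C(Cl)=O)c2c1)O[C@H](Cc1ccc(OCC=C)c(OCC=C)c1)C(=O)OCC=C
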